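## Structural features

The target is a dihydrochalcone whose ring A is fused to a seven-membered oxygen ring. In 1-benzoxepine numbering the 2,5-dihydro-1-benzoxepine is O1, C2H2, C3(CH3)=C4H, C5H2, C5a, C9a. Ring A carries hydroxyls at C6 and C8, the ketone carbon at C7 and its only hydrogen at C9, and the ketone runs through a two-carbon chain to a catechol (ring B). There is no stereocentre, so none stand next to each other; the single alkene C3=C4 is trisubstituted and held cis by the ring, and the problem is one of constitution only. Ring A is a phloroglucinol core with three differentiated oxygens, and the acyl group must sit at C7 between the two free hydroxyls and not at the similar position C9. Fragile points are: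
- the allyl aryl ether O1–C2;
- the C5 methylene, benzylic and allylic, whose anion can expel the O1 phenoxide;
- the C6 hydroxyl, which stands to C3=C4 as in an ortho-prenylphenol and can add to it under acid;
- the free catechol and acylphloroglucinol, which are oxidisable.

The real difficulty is twofold: making the oxepine with the methyl-bearing alkene exactly at C3=C4, and placing the ketone regiospecifically at C7. The key step uses the fact that O1–C2 and C4–C5–C5a of the oxepine are the O1–C2=C3–C4–C4a unit of a 4H-chromene with one extra carbon, C3, wedged between the two enol ether carbons. A dihalocarbene supplies that carbon and leaves on it the halogen that later becomes the methyl group.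

## Logic of the disconnections

**21 to 20.** No skeletal bond is cut; four phenolic O–H bonds become O–CH2OCH3 bonds. The free phenols would not survive the organolithium, carbene and palladium steps, and the acetals on O6 and O8 also direct the metalation that marks C7. The gain is a set of non-acidic, non-oxidisable intermediates. The demand is a final acid treatment mild enough for C3=C4 and the O1–C2 allyl ether.

**20 to 15 and 18.** The C7–C(=O) bond is cut. This is the most convergent cut, and the ketone has to arrive after every hydride, carbene and Lewis acid step. Two fragments of similar size result. The forward step needs a nucleophilic C7 that is not C9 and is formed without touching the C5 and C2 hydrogens, hence bromine–lithium exchange at low temperature, and an acyl donor that stops at the ketone.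

**18 to 17 to 16.** The amide C–N bond and two O–acetal bonds are cut. This is routine, and the only demand is that the amine reacts at the activated acid before the catechol does.

**15 to 14 to 13.** The C2–H bond is traced back to C2–OCH3 and the C3–CH3 bond to C3–Br. These are exactly the two groups that the ring expansion leaves behind, so no extra functional group manipulation is needed. Two demands follow: palladium must choose the alkenyl bromide over the aryl bromide, and the acetal reduction must spare the methoxymethyl ethers. Methylation is therefore placed first, because the methyl-substituted acetal ionises more easily and allows the mildest reduction.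

**13 to 10 and 11 (key).** The bonds C2–C3 and C3–C4 are cut and C3 is removed as the one-carbon unit of 11. The seven-membered ring problem becomes a six-membered enol ether. The forward step must add the carbene to the enol ether and not to the arene, open the cyclopropane in one sense only, and capture the cation at C2.

**10 to 8.** The C6–Br bond of the chromene, the later C7–Br bond, is cut. The regiochemical decision for the acyl group is taken here, on a robust and cheap intermediate: the ring oxygen of 8 is a poor ligand for lithium and 8 has no base-labile oxepine. The bromine is a spectator in the key step, so 10 and 13 keep the chromene and 3-bromo-2-methoxy-2,5-dihydro-1-benzoxepine skeletons. The demand is lithiation between the two acetals.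

**8 to 6, 5 and 4.** The enol ether C2=C3 is traced to a lactol and then to a lactone, and the two O–acetal bonds are cut. Only functional group changes on a chroman-2-one are involved. The demands are a dehydration that is not acidic and a reduction that stops at the lactol.

**4 to 1 and 2.** The C4–C4a bond and the lactone O1–C2 bond are cut. The three ring positions of 1 are equivalent, so the annulation has no regiochemistry. The demand is that only one of the three positions reacts.

## Other disconnections considered

**Alternative 1:** Ring A is built last. The cut runs through C5a–C6, C6–C7 and C8–C9. It leaves the oxepine as the monocyclic diazoketone 2-diazo-1-(3-methyl-2,5-dihydrooxepin-7-yl)ethanone A1. The side chain sits on the siloxyalkyne A2, a triisopropylsilyl ynol ether whose second alkyne carbon carries the dioxolane-masked 3-arylpropanoyl group. Forward, irradiation of A1 should trigger a Wolff rearrangement to ketene A3, which adds A2 in a [2+2] sense; four-electron opening and six-electron closure then give phenol A4.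
- In favour: the position of every ring A substituent follows from the connectivity of the partners, so the acyl carbon must end between O6 and O8. On this point it is better than the chosen plan, which needs a directed metalation to tell C7 from C9. It is also convergent at a late stage.
- Against: A1 is a diazoketone on the oxygen-bearing carbon of a cyclic enol ether that also holds a skipped diene. It needs its own multistep synthesis and is sensitive to acid and light beyond the wanted event. A2 is hindered at the propargylic ketal carbon and hydrolytically labile. Three kinds of protecting group remain after the annulation, and the dioxolane flanked by two ortho oxygens would need stronger acid than the last step of the chosen route.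
- Comparison: on structure it solves the arene pattern best but does not simplify the oxepine, which must still be made, and as a less stable monocycle. On mechanism the pericyclic cascade is as predictable as the ring expansion. On step economy it is clearly longer.

**Alternative 2:** The cut is C5–C5a. The precursor is the Z-allylic carbonate A5, in which the oxygen para to the ketone of a 2,4,6-trioxygenated aryl ketone carries the chain O1–C2–C3(CH3)=C4–C5–OCO2CH3. Forward, Pd(PPh3)4 ionises the carbonate and the ring carbon next to the ether oxygen attacks the C5 terminus, closing the oxepine to A6.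
- In favour: the aryl ketone core is mirror-symmetric about the C7–C9a axis, so the two possible ring carbons are equivalent and the ketone is at C7 automatically. The ketone can be put on 1 at the outset, and ring A needs no protection. On regiochemistry of the arene and on step count this is better than the chosen plan.
- Against: the closure is a seven-membered attack at the remote terminus. It competes with attack at the methyl-bearing terminus, which gives a five-membered ring with a quaternary carbon. It also competes with syn–anti isomerisation of the Z-configured allyl unit, after which a cis alkene in a seven-membered ring can no longer form. The O1–C2 aryl allyl ether of A5 and A6 is itself an allylic leaving group for zerovalent palladium. The diphenylmethylene ketal needs hydrogenolysis or hot acid, neither attractive beside the alkene.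
- Comparison: structure and step economy favour this alternative. Mechanistic security favours the chosen plan, in which the ring size and the alkene position cannot vary.

**Alternative 3:** Two bonds at adjacent carbons are cut, C6–O and C7–C(=O). The partners are the silyl triflate A7 and 3-[3,4-bis(methoxymethoxy)phenyl]propanoic acid A9. Forward, CsF should convert A7 into aryne A8; the carboxylate oxygen of A9 adds at C6 and the C7 anion takes the acyl group from that oxygen to give A10.
- In favour: ketone and C6 hydroxyl arrive in one convergent step without any organolithium, which is better than the chosen plan on base sensitivity. The C8 alkoxy group steers the oxygen nucleophile to C6, a rule as reliable as the bromine–lithium exchange of the chosen plan, so the two are equal on that point.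
- Against: A7 is a pentasubstituted arene with adjacent silyl and triflate groups on a finished dihydrobenzoxepine. Making it requires the same ortho-functionalisation choice between C7 and C9, plus differentiation of O6 from O8, so the difficulty is moved and not removed. Simple O–H addition giving the aryl ester without acyl shift competes, and the reactive triple bond of A8 lies next to the C5 methylene and the C3=C4 alkene. The oxepine still has to come from another method.
- Comparison: convergence and mildness are attractive and the final deprotection is the same as in the chosen plan. The overall sequence is probably longer because of A7, and the partition of the key step is less predictable.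

Key step: step 6

Assumption: oxepines are numbered as 1-benzoxepines and chromenes as chromenes throughout; 6, 7, 12, 13 and 14 are racemic and their stereocentres are removed before the target, which has none.

## Route

Step 1
Reactants: 1 phloroglucinol (benzene-1,3,5-triol); 2 acrylic acid
Product: 4 5,7-dihydroxy-3,4-dihydro-2H-chromen-2-one, via 3-(2,4,6-trihydroxyphenyl)propanoic acid 3 (not isolated)
Conditions: 1 in excess, Amberlyst-15, toluene, reflux, Dean–Stark
Reagents that add atoms: none
Why: Acid-catalysed conjugate Friedel–Crafts alkylation of the very nucleophilic triol should give acid 3, which lactonises onto an ortho hydroxyl as water is removed; the three ring positions of 1 are equivalent, so there is no regiochemistry, and the excess of 1 limits a second annulation.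

Step 2
Reactants: 4 5,7-dihydroxy-3,4-dihydro-2H-chromen-2-one
Product: 5 5,7-bis(methoxymethoxy)-3,4-dihydro-2H-chromen-2-one
Conditions: MOMCl, iPr2NEt, CH2Cl2, 0 °C → rt
Reagents that add atoms: chloromethyl methyl ether, COCCl
Why: O-Alkylation of both phenols under amine base; the aryl lactone meets no nucleophile under these anhydrous conditions.

Step 3
Reactants: 5 5,7-bis(methoxymethoxy)-3,4-dihydro-2H-chromen-2-one
Product: 6 5,7-bis(methoxymethoxy)-3,4-dihydro-2H-chromen-2-ol (racemic lactol)
Conditions: i-Bu2AlH, CH2Cl2, −78 °C; aq. KNaC4H4O6
Reagents that add atoms: none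
Why: Partial reduction of a lactone: the tetrahedral aluminium hemiacetal is stable at −78 °C and collapses only on work-up, and the aryl acetals are inert to the hydride; the new centre is racemic and is removed in step 4.

Step 4
Reactants: 6 5,7-bis(methoxymethoxy)-3,4-dihydro-2H-chromen-2-ol
Product: 8 5,7-bis(methoxymethoxy)-4H-chromene, via chroman-2-yl methanesulfonate 7 (not isolated)
Conditions: MsCl, Et3N, CH2Cl2, 0 → 40 °C
Reagents that add atoms: methanesulfonyl chloride, CS(=O)(=O)Cl (its atoms stay only in intermediate 7)
Why: Sulfonylation of the anomeric hydroxyl gives 7, which ionises to the aryl-stabilised oxocarbenium ion and loses a C3 proton to the amine; this lactol-to-enol-ether dehydration is standard for tetrahydropyranols and 2-deoxy sugar lactols, and the basic medium spares the acetals and the enol ether.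

Step 5
Reactants: 8 5,7-bis(methoxymethoxy)-4H-chromene
Product: 10 6-bromo-5,7-bis(methoxymethoxy)-4H-chromene, via chromen-6-yllithium 9 (not isolated)
Conditions: n-BuLi, THF, −20 → 0 °C; BrCl2C–CCl2Br, −78 °C → rt
Reagents that add atoms: 1,2-dibromo-1,1,2,2-tetrachloroethane, ClC(Cl)(Br)C(Cl)(Cl)Br; n-butyllithium, [Li]CCCC (its lithium stays only in intermediate 9)
Why: Directed ortho-metalation: C6–H lies between two chelating methoxymethoxy groups, whereas C8–H has one such group and the ring oxygen, whose lone pairs are shared between the arene and the enol ether; the C4 methylene is not acidified because its anion would be a cyclic eight-electron pyranyl anion, and the bromine donor brominates the aryllithium without touching the enol ether.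

Step 6
Reactants: 10 6-bromo-5,7-bis(methoxymethoxy)-4H-chromene; 11 bromoform
Product: 13 3,7-dibromo-2-methoxy-6,8-bis(methoxymethoxy)-2,5-dihydro-1-benzoxepine (racemic), via dibromocyclopropane adduct 12 (not isolated)
Conditions: CHBr3, KOC(CH3)3, pentane, −20 → 0 °C; filtration, solvent exchange; AgOAc, MeOH, 25 → 50 °C, dark
Reagents that add atoms: methanol, CO
Why: α-Elimination of 11 gives singlet dibromocarbene, which adds suprafacially to the most electron-rich π bond of 10, the enol ether C2=C3, forming the later C2–C3 and C3–C4 bonds in the cis-fused cyclopropane 12. The silver cation then pulls off the endo bromide while the cyclopropane bond shared with the pyran ring opens in a disrotatory two-electron electrocyclic process; only departure of the endo bromide turns the ring carbons inward, which is what a cis allyl cation in a seven-membered ring requires. The ring is therefore not closed by a cyclisation but enlarged from six to seven members by cleavage of the old C2–C3 bond, and the exo bromine stays on the inserted carbon C3. The cation is delocalised over C2, C4 and O1, and methanol should add at C2, where the oxocarbenium character is concentrated, and not at C4, giving the mixed acetal. The closest known reaction type is dihalocarbene addition to cyclic enol ethers (dihydropyrans, glycals, 4H-chromenes) followed by silver-assisted ring expansion to 3-halo-2-alkoxy oxepines. The two stereocentres of 12 are fixed cis by the carbene addition and vanish on opening; the acetal carbon C2 of 13 forms without control and is removed in step 8. The step needs chemoselectivity for the enol ether over the arene, which the bromine and the two flanking acetals of ring A help by deactivating and shielding it, and one sense of opening, which the ring fusion enforces.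

Step 7
Reactants: 13 3,7-dibromo-2-methoxy-6,8-bis(methoxymethoxy)-2,5-dihydro-1-benzoxepine
Product: 14 7-bromo-2-methoxy-6,8-bis(methoxymethoxy)-3-methyl-2,5-dihydro-1-benzoxepine (racemic)
Conditions: MeZnCl (1.2 equiv), Pd(PPh3)4 (cat.), THF, 25 → 45 °C
Reagents that add atoms: methylzinc chloride, C[Zn]Cl
Why: Negishi coupling: oxidative addition of zerovalent palladium into the alkenyl C3–Br bond is much faster than into the aryl C7–Br bond, which is electron-rich and flanked by two ortho acetal oxygens, so a small excess of the zinc reagent should methylate C3 only; β-alkoxide elimination from the alkenylpalladium would need a seven-membered cyclic allene and is closed.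

Step 8
Reactants: 14 7-bromo-2-methoxy-6,8-bis(methoxymethoxy)-3-methyl-2,5-dihydro-1-benzoxepine
Product: 15 7-bromo-6,8-bis(methoxymethoxy)-3-methyl-2,5-dihydro-1-benzoxepine
Conditions: Et3SiH, BF3·OEt2, CH2Cl2, −78 °C
Reagents that add atoms: none
Why: Ionic hydrogenation of a mixed acetal: BF3 removes the exocyclic methoxide to give the allyl-stabilised oxocarbenium ion and the silane delivers hydride to C2, as in the reduction of 2-alkoxychromans and 2,3-unsaturated glycosides; a substituted allylic acetal ionises far faster than a formaldehyde acetal, and methyl in place of bromine at C3 makes ionisation easier, so −78 °C should spare the methoxymethyl ethers; the only stereocentre is erased.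

Step 9
Reactants: 16 3-(3,4-dihydroxyphenyl)propanoic acid
Product: 17 3-(3,4-dihydroxyphenyl)-N-methoxy-N-methylpropanamide
Conditions: MeNHOMe·HCl, EDC·HCl, HOBt (cat.), iPr2NEt, DMF, 0 °C → rt, under N2
Reagents that add atoms: N,O-dimethylhydroxylamine hydrochloride, CNOC.Cl
Why: Carbodiimide amide coupling: the amine out-competes the phenols for the active ester, so the catechol need not be protected first.

Step 10
Reactants: 17 3-(3,4-dihydroxyphenyl)-N-methoxy-N-methylpropanamide
Product: 18 3-[3,4-bis(methoxymethoxy)phenyl]-N-methoxy-N-methylpropanamide
Conditions: MOMCl, iPr2NEt, CH2Cl2, 0 °C → rt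
Reagents that add atoms: chloromethyl methyl ether, COCCl
Why: O-Alkylation of both catechol hydroxyls; the Weinreb amide is inert under these conditions.

Step 11
Reactants: 15 7-bromo-6,8-bis(methoxymethoxy)-3-methyl-2,5-dihydro-1-benzoxepine; 18 3-[3,4-bis(methoxymethoxy)phenyl]-N-methoxy-N-methylpropanamide
Product: 20 3-[3,4-bis(methoxymethoxy)phenyl]-1-[6,8-bis(methoxymethoxy)-3-methyl-2,5-dihydro-1-benzoxepin-7-yl]propan-1-one, via benzoxepin-7-yllithium 19 (not isolated)
Conditions: t-BuLi (2 equiv), THF, −78 °C; 18, −78 → 0 °C; H2O
Reagents that add atoms: tert-butyllithium, [Li]C(C)(C)C (its lithium stays only in intermediate 19)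
Why: Bromine–lithium exchange at −78 °C is faster than deprotonation of the C5 or C2 methylene and puts lithium at C7 only, chelated by both neighbouring acetals; addition to the Weinreb amide gives a chelated tetrahedral adduct that cannot add a second time and releases the ketone on hydrolysis.

Step 12
Reactants: 20 3-[3,4-bis(methoxymethoxy)phenyl]-1-[6,8-bis(methoxymethoxy)-3-methyl-2,5-dihydro-1-benzoxepin-7-yl]propan-1-one
Product: 21 3-(3,4-dihydroxyphenyl)-1-(6,8-dihydroxy-3-methyl-2,5-dihydro-1-benzoxepin-7-yl)propan-1-one (CNP0203471.0)
Conditions: HCl (aq.), MeOH, 40 °C, degassed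
Reagents that add atoms: none
Why: Acid-catalysed acetal exchange with methanol removes all four methoxymethyl groups, the two beside the ketone fastest through hydrogen-bond assistance; dilute acid at moderate temperature is the usual compromise that leaves prenyl-type alkenes and aryl allyl ethers intact, and no stereocentre is involved.

## Compound list

1 | phloroglucinol (benzene-1,3,5-triol) | Oc1cc(O)cc(O)c1 | starting material
2 | acrylic acid | C=CC(=O)O | starting material
3 | 3-(2,4,6-trihydroxyphenyl)propanoic acid | OC(=O)CCc1c(O)cc(O)cc1O | intermediate (not isolated)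
4 | 5,7-dihydroxy-3,4-dihydro-2H-chromen-2-one | O=C1CCc2c(O)cc(O)cc2O1 | intermediate
5 | 5,7-bis(methoxymethoxy)-3,4-dihydro-2H-chromen-2-one | O=C1CCc2c(OCOC)cc(OCOC)cc2O1 | intermediate
6 | 5,7-bis(methoxymethoxy)-3,4-dihydro-2H-chromen-2-ol, racemic, one enantiomer drawn | O[C@H]1CCc2c(OCOC)cc(OCOC)cc2O1 | intermediate
7 | 5,7-bis(methoxymethoxy)-3,4-dihydro-2H-chromen-2-yl methanesulfonate, racemic, one enantiomer drawn | CS(=O)(=O)O[C@H]1CCc2c(OCOC)cc(OCOC)cc2O1 | intermediate (not isolated)
8 | 5,7-bis(methoxymethoxy)-4H-chromene | C1=COc2cc(OCOC)cc(OCOC)c2C1 | intermediate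
9 | [5,7-bis(methoxymethoxy)-4H-chromen-6-yl]lithium | C1=COc2cc(OCOC)c([Li])c(OCOC)c2C1 | intermediate (not isolated)
10 | 6-bromo-5,7-bis(methoxymethoxy)-4H-chromene | C1=COc2cc(OCOC)c(Br)c(OCOC)c2C1 | intermediate (precursor of the key step)
11 | bromoform (tribromomethane) | BrC(Br)Br | starting material
12 | 1,1,5-tribromo-4,6-bis(methoxymethoxy)-1,1a,7,7a-tetrahydrocyclopropa[b]chromene, cis-fused, racemic, one enantiomer drawn | BrC1(Br)[C@H]2Cc3c(OCOC)c(Br)c(OCOC)cc3O[C@@H]12 | intermediate (not isolated)
13 | 3,7-dibromo-2-methoxy-6,8-bis(methoxymethoxy)-2,5-dihydro-1-benzoxepine, racemic, one enantiomer drawn | CO[C@H]1Oc2cc(OCOC)c(Br)c(OCOC)c2CC=C1Br | intermediate (product of the key step)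
14 | 7-bromo-2-methoxy-6,8-bis(methoxymethoxy)-3-methyl-2,5-dihydro-1-benzoxepine, racemic, one enantiomer drawn | CO[C@H]1Oc2cc(OCOC)c(Br)c(OCOC)c2CC=C1C | intermediate
15 | 7-bromo-6,8-bis(methoxymethoxy)-3-methyl-2,5-dihydro-1-benzoxepine | CC1=CCc2c(cc(OCOC)c(Br)c2OCOC)OC1 | intermediate
16 | 3-(3,4-dihydroxyphenyl)propanoic acid | OC(=O)CCc1ccc(O)c(O)c1 | starting material
17 | 3-(3,4-dihydroxyphenyl)-N-methoxy-N-methylpropanamide | CON(C)C(=O)CCc1ccc(O)c(O)c1 | intermediate
18 | 3-[3,4-bis(methoxymethoxy)phenyl]-N-methoxy-N-methylpropanamide | CON(C)C(=O)CCc1ccc(OCOC)c(OCOC)c1 | intermediate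
19 | [6,8-bis(methoxymethoxy)-3-methyl-2,5-dihydro-1-benzoxepin-7-yl]lithium | CC1=CCc2c(cc(OCOC)c([Li])c2OCOC)OC1 | intermediate (not isolated)
20 | 3-[3,4-bis(methoxymethoxy)phenyl]-1-[6,8-bis(methoxymethoxy)-3-methyl-2,5-dihydro-1-benzoxepin-7-yl]propan-1-one | CC1=CCc2c(cc(OCOC)c(C(=O)CCc3ccc(OCOC)c(OCOC)c3)c2OCOC)OC1 | intermediate
21 | 3-(3,4-dihydroxyphenyl)-1-(6,8-dihydroxy-3-methyl-2,5-dihydro-1-benzoxepin-7-yl)propan-1-one | CC1=CCc2c(cc(O)c(C(=O)CCc3ccc(O)c(O)c3)c2O)OC1 | target

## Step count and least certain steps

Total: 12 steps, 10 on the main line and 2 for fragment 18. Longest linear sequence: 10 steps (steps 1 to 8, 11 and 12).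

**Step 6 (key step).** The most likely failure is sluggish or unselective ionisation of the cyclopropane, because the aryl ring oxygen is a weaker donor than the oxygen of an alkyl enol ether. Loss of a C5 proton from the allyl cation, which would drain material into a fully conjugated benzoxepine, is the second risk. The fallback gives up the ring expansion and closes the oxepine by olefin metathesis; it sets out from 10 and returns at 15. Ozonolysis of the enol ether of 10 (O3, CH2Cl2, −78 °C; Me2S) should give 4-bromo-3,5-bis(methoxymethoxy)-2-(2-oxoethyl)phenyl formate F1. K2CO3 in methanol removes the formyl group and the phenol closes onto the aldehyde to give 5-bromo-4,6-bis(methoxymethoxy)-2,3-dihydro-1-benzofuran-2-ol F2. Wittig methylenation of this lactol (Ph3P=CH2, THF) gives 4-bromo-3,5-bis(methoxymethoxy)-2-(prop-2-en-1-yl)phenol F3. O-Alkylation with 3-chloro-2-methylprop-1-ene (K2CO3, DMF) gives 2-bromo-1,3-bis(methoxymethoxy)-5-[(2-methylprop-2-en-1-yl)oxy]-4-(prop-2-en-1-yl)benzene F4. Ring-closing metathesis with the second-generation Grubbs catalyst (CH2Cl2, 40 °C) should then give 15, with the cis alkene enforced by the ring.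

**Step 8.** The most likely failure is competing ionisation of the formaldehyde acetals, so that protecting groups are lost. Hydride capture of the ring-opened oxocarbenium ion, which would cleave O1–C2, is the second risk. The fallback avoids any Lewis acid; it sets out from 10 and returns at 15. Carbene addition as in step 6 gives 12, which is opened with AgNO3 in aqueous acetone to 3,7-dibromo-6,8-bis(methoxymethoxy)-2,5-dihydro-1-benzoxepin-2-ol F5, a lactol in equilibrium with its hydroxy enal. NaBH4 with CeCl3·7H2O in methanol reduces the open form to (E)-2-bromo-4-[3-bromo-6-hydroxy-2,4-bis(methoxymethoxy)phenyl]but-2-en-1-ol F6. Mitsunobu etherification (PPh3, diisopropyl azodicarboxylate, THF) closes O1–C2 to 3,7-dibromo-6,8-bis(methoxymethoxy)-2,5-dihydro-1-benzoxepine F7. The Negishi conditions of step 7 then give 15.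

**Step 5.** The most likely failure is metalation beside the ring oxygen at C8 in competition with metalation between the two acetals, which would put the bromine, and later the ketone, on the wrong carbon. If C8 metalation prevails, the fallback turns it into a blocking step; it sets out from 8 and returns at 10. Lithiation to [5,7-bis(methoxymethoxy)-4H-chromen-8-yl]lithium F8 and quenching with Me3SiCl give [5,7-bis(methoxymethoxy)-4H-chromen-8-yl]trimethylsilane F9. A second lithiation can then occur only at C6, giving [5,7-bis(methoxymethoxy)-8-(trimethylsilyl)-4H-chromen-6-yl]lithium F10, and the bromine donor of step 5 gives [6-bromo-5,7-bis(methoxymethoxy)-4H-chromen-8-yl]trimethylsilane F11. Protodesilylation with Bu4NF in wet DMF at 80 °C, which the two flanking oxygens assist, returns 10.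

**Step 4.** The most likely failure is sulfonylation of the phenol of the ring-opened hydroxy aldehyde tautomer instead of the lactol hydroxyl, or oligomerisation of the enol ether by the ammonium salts. The fallback is a neutral elimination through sulfur; it sets out from 6 and returns at 8. Treatment of 6 with PhSSPh and Bu3P gives 5,7-bis(methoxymethoxy)-2-(phenylsulfanyl)-3,4-dihydro-2H-chromene F12. Oxidation with mCPBA at −78 °C gives 2-(benzenesulfinyl)-5,7-bis(methoxymethoxy)-3,4-dihydro-2H-chromene F13. Thermal syn-elimination in toluene at 110 °C with Et3N present gives 8.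

**Step 12.** The most likely failure is acid-induced addition of the freed C6 hydroxyl to C3=C4, or ionisation of the O1–C2 allyl ether, before all four acetals are gone. The fallback exchanges the acetals for silyl ethers in a buffered aprotic medium; it sets out from 20 and returns at 21. Me3SiOTf with 2,2'-bipyridyl in CH2Cl2 at 0 °C converts 20 into 3-[3,4-bis(trimethylsilyloxy)phenyl]-1-[3-methyl-6,8-bis(trimethylsilyloxy)-2,5-dihydro-1-benzoxepin-7-yl]propan-1-one F14. Water with a trace of K2CO3 in methanol then hydrolyses the silyl ethers to 21 without strong Brønsted acid.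

## Further compounds

F1 | step 6 | 4-bromo-3,5-bis(methoxymethoxy)-2-(2-oxoethyl)phenyl formate | O=CCc1c(OC=O)cc(OCOC)c(Br)c1OCOC
F2 | step 6 | 5-bromo-4,6-bis(methoxymethoxy)-2,3-dihydro-1-benzofuran-2-ol, racemic, one enantiomer drawn | O[C@@H]1Cc2c(OCOC)c(Br)c(OCOC)cc2O1
F3 | step 6 | 4-bromo-3,5-bis(methoxymethoxy)-2-(prop-2-en-1-yl)phenol | C=CCc1c(O)cc(OCOC)c(Br)c1OCOC
F4 | step 6 | 2-bromo-1,3-bis(methoxymethoxy)-5-[(2-methylprop-2-en-1-yl)oxy]-4-(prop-2-en-1-yl)benzene | C=CCc1c(OCC(C)=C)cc(OCOC)c(Br)c1OCOC
F5 | step 8 | 3,7-dibromo-6,8-bis(methoxymethoxy)-2,5-dihydro-1-benzoxepin-2-ol, racemic, one enantiomer drawn | O[C@H]1Oc2cc(OCOC)c(Br)c(OCOC)c2CC=C1Br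
F6 | step 8 | (E)-2-bromo-4-[3-bromo-6-hydroxy-2,4-bis(methoxymethoxy)phenyl]but-2-en-1-ol | OC/C(Br)=C\Cc1c(O)cc(OCOC)c(Br)c1OCOC
F7 | step 8 | 3,7-dibromo-6,8-bis(methoxymethoxy)-2,5-dihydro-1-benzoxepine | BrC1=CCc2c(cc(OCOC)c(Br)c2OCOC)OC1
F8 | step 5 | [5,7-bis(methoxymethoxy)-4H-chromen-8-yl]lithium | C1=COc2c([Li])c(OCOC)cc(OCOC)c2C1
F9 | step 5 | [5,7-bis(methoxymethoxy)-4H-chromen-8-yl]trimethylsilane | C1=COc2c([Si](C)(C)C)c(OCOC)cc(OCOC)c2C1
F10 | step 5 | [5,7-bis(methoxymethoxy)-8-(trimethylsilyl)-4H-chromen-6-yl]lithium | C1=COc2c([Si](C)(C)C)c(OCOC)c([Li])c(OCOC)c2C1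
F11 | step 5 | [6-bromo-5,7-bis(methoxymethoxy)-4H-chromen-8-yl]trimethylsilane | C1=COc2c([Si](C)(C)C)c(OCOC)c(Br)c(OCOC)c2C1
F12 | step 4 | 5,7-bis(methoxymethoxy)-2-(phenylsulfanyl)-3,4-dihydro-2H-chromene, racemic, one enantiomer drawn | COCOc1cc(OCOC)c2CC[C@H](Sc3ccccc3)Oc2c1
F13 | step 4 | 2-(benzenesulfinyl)-5,7-bis(methoxymethoxy)-3,4-dihydro-2H-chromene, mixture of diastereomers | COCOc1cc(OCOC)c2CCC(S(=O)c3ccccc3)Oc2c1
F14 | step 12 | 3-[3,4-bis(trimethylsilyloxy)phenyl]-1-[3-methyl-6,8-bis(trimethylsilyloxy)-2,5-dihydro-1-benzoxepin-7-yl]propan-1-one | CC1=CCc2c(cc(O[Si](C)(C)C)c(C(=O)CCc3ccc(O[Si](C)(C)C)c(O[Si](C)(C)C)c3)c2O[Si](C)(C)C)OC1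
A1 | alternative 1 | 2-diazo-1-(3-methyl-2,5-dihydrooxepin-7-yl)ethanone | CC1=CCC=C(C(=O)C=[N+]=[N-])OC1
A2 | alternative 1 | ({2-[2-(3,4-bis(methoxymethoxy)phenyl)ethyl]-1,3-dioxolan-2-yl}ethynyloxy)triisopropylsilane | CC(C)[Si](C(C)C)(C(C)C)OC#CC1(CCc2ccc(OCOC)c(OCOC)c2)OCCO1
A3 | alternative 1 | 2-(3-methyl-2,5-dihydrooxepin-7-yl)ethenone | O=C=CC1=CCC=C(C)CO1
A4 | alternative 1 | 7-{2-[2-(3,4-bis(methoxymethoxy)phenyl)ethyl]-1,3-dioxolan-2-yl}-3-methyl-8-(triisopropylsilyloxy)-2,5-dihydro-1-benzoxepin-6-ol | CC1=CCc2c(cc(O[Si](C(C)C)(C(C)C)C(C)C)c(C3(CCc4ccc(OCOC)c(OCOC)c4)OCCO3)c2O)OC1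
A5 | alternative 2 | (Z)-4-{4-[3-(2,2-diphenyl-1,3-benzodioxol-5-yl)propanoyl]-3,5-dihydroxyphenoxy}-3-methylbut-2-en-1-yl methyl carbonate | COC(=O)OC/C=C(/C)COc1cc(O)c(C(=O)CCc2ccc3OC(c4ccccc4)(c4ccccc4)Oc3c2)c(O)c1
A6 | alternative 2 | 1-(6,8-dihydroxy-3-methyl-2,5-dihydro-1-benzoxepin-7-yl)-3-(2,2-diphenyl-1,3-benzodioxol-5-yl)propan-1-one | CC1=CCc2c(cc(O)c(C(=O)CCc3ccc4OC(c5ccccc5)(c5ccccc5)Oc4c3)c2O)OC1
A7 | alternative 3 | 8-(methoxymethoxy)-3-methyl-7-(trimethylsilyl)-2,5-dihydro-1-benzoxepin-6-yl trifluoromethanesulfonate | CC1=CCc2c(cc(OCOC)c([Si](C)(C)C)c2OS(=O)(=O)C(F)(F)F)OC1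
A8 | alternative 3 | 6,7-didehydro-8-(methoxymethoxy)-3-methyl-2,5-dihydro-1-benzoxepine (aryne) | CC1=CCC2=C(C=C(OCOC)C#C2)OC1
A9 | alternative 3 | 3-[3,4-bis(methoxymethoxy)phenyl]propanoic acid | OC(=O)CCc1ccc(OCOC)c(OCOC)c1
A10 | alternative 3 | 3-[3,4-bis(methoxymethoxy)phenyl]-1-[6-hydroxy-8-(methoxymethoxy)-3-methyl-2,5-dihydro-1-benzoxepin-7-yl]propan-1-one | CC1=CCc2c(cc(OCOC)c(C(=O)CCc3ccc(OCOC)c(OCOC)c3)c2O)OC1
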